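1. Last operations: unmask the phenol; make C10–Br/C11–OH by SN2 bromide opening of a (10S,11S)-epoxide.
2. 15-membered lactone (the last ring formed): aryl bromide + CO + (14S)-14,15-epoxide, a carbonylative bromo-acylation that makes the C14–O ester and the C15–Br bond together.
3. Ar–CH2–C2 bond by Negishi coupling of a benzylic zinc reagent with the ring A enol triflate; C9–C10 bond by B-alkyl Suzuki coupling with an (E)-alkenyl iodide; both epoxides from one double Shi epoxidation.
4. C6–Br and the C7 quaternary centre by a bromonium-triggered semipinacol rearrangement (1,2-shift of an ethenyl group) of an enantioenriched 1-ethenylcyclohex-2-enol.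
5. Ring order: ring A is carried from a cyclohexenone and functionalised by the 1,2-shift, the arene comes from a cresol, the macrolactone is closed last.

Assumption: positions are given in the diterpenoid numbering of the natural product (C1 benzylic CH2, C2=C3 ring alkene, C6 CHBr, C7 quaternary, C10 CHBr, C11 C(OH)Me, C14 CH–O, C15 CMe2Br); read from the SMILES, the target is 6S,7S,10R,11S,14S.

Step 1
Reactants: 1 2-methylcyclohex-2-en-1-one
Product: 2 (S)-1-ethenyl-2-methylcyclohex-2-en-1-ol
Conditions: Zn(CH=CH2)2 (1.6 equiv; from CH2=CHMgBr + ZnCl2, MgBrCl precipitated with 1,4-dioxane and filtered off), Ti(OiPr)4 (1.2 equiv), trans-1,2-bis(2-hydroxycamphor-10-sulfonamido)cyclohexane ligand (10 mol %, antipode giving Si-face attack), toluene, rt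
Reagents that add atoms: vinylmagnesium bromide C=C[Mg]Br (transmetallated in the flask to divinylzinc C=C[Zn]C=C)
Why: Titanium-promoted, bis(sulfonamide)diol-controlled enantioselective 1,2-addition of a diorganozinc to a ketone (established for dialkyl- and alkenylzinc reagents with 2-substituted cycloalkenones, the α-methyl group suppressing conjugate addition); Si-face vinyl transfer sets the (S)-carbinol, the only source of absolute configuration for ring A.

Step 2
Reactants: 2 (S)-1-ethenyl-2-methylcyclohex-2-en-1-ol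
Product: 3 (2S,3S)-3-bromo-2-ethenyl-2-methylcyclohexan-1-one
Conditions: NBS (1.1 equiv), CH2Cl2, −40 → 0 °C, dark
Reagents that add atoms: N-bromosuccinimide O=C1CCC(=O)N1Br
Why: Halonium-induced semipinacol rearrangement of a tertiary allylic alcohol: Br+ adds to the electron-rich trisubstituted ring alkene syn to OH, the ethenyl group antiperiplanar to the bromonium C–Br bond undergoes a cationic 1,2-shift as the carbinol collapses to the ketone, so the carbinol chirality is transferred stereospecifically into the C7 quaternary centre (ethenyl trans to Br, methyl cis) and the C6–Br centre, while the bromonium on the other face has no antiperiplanar migrating group and reverts.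

Step 3
Reactants: 3 (2S,3S)-3-bromo-2-ethenyl-2-methylcyclohexan-1-one
Product: 4 (2S,3S,6RS)-3-bromo-2-ethenyl-2,6-dimethylcyclohexan-1-one
Conditions: LiN(iPr)2 (1.05 equiv), THF, −78 °C; MeI, −78 → −20 °C
Reagents that add atoms: iodomethane CI
Why: Kinetic lithium enolate alkylation at the only enolisable α-carbon (C3); the new centre is an epimer mixture that is erased in step 4, and E1cB loss of bromide is impossible because the carbon between C=O and CHBr is quaternary.

Step 4
Reactants: 4 (2S,3S,6RS)-3-bromo-2-ethenyl-2,6-dimethylcyclohexan-1-one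
Product: 5 (5S,6S)-5-bromo-6-ethenyl-2,6-dimethylcyclohex-1-en-1-yl trifluoromethanesulfonate
Conditions: KN(SiMe3)2, THF, −78 → 0 °C; PhNTf2, 0 °C
Reagents that add atoms: N-phenylbis(trifluoromethanesulfonimide) O=S(=O)(N(c1ccccc1)S(=O)(=O)C(F)(F)F)C(F)(F)F
Why: Enolate O-sulfonylation; only C3–H can be removed, so the tetrasubstituted C2=C3 enol triflate forms regiospecifically (the 2,2,6-trisubstituted cyclohexanone case is well precedented) and C6/C7 are untouched.

Step 5
Reactants: 6 5-bromo-2-methylpent-2-ene
Product: 7 6-methylhept-5-en-1-yne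
Conditions: LiC≡CH·H2NCH2CH2NH2, DMSO, 10 °C → rt
Reagents that add atoms: lithium acetylide–ethylenediamine complex [Li]C#C.NCCN
Why: SN2 alkylation of lithium acetylide by a primary homoallylic bromide in DMSO; no stereocentre is involved.

Step 6
Reactants: 7 6-methylhept-5-en-1-yne
Product: 9 (E)-1-iodo-2,6-dimethylhepta-1,5-diene, via alkenylalane 8 (not isolated)
Conditions: AlMe3 (2 equiv), Cp2ZrCl2 (25 mol %), CH2Cl2, 0 °C → rt; I2, THF, −30 °C
Reagents that add atoms: trimethylaluminium C[Al](C)C; iodine [I][I]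
Why: Negishi zirconium-catalysed carboalumination (syn addition of Me–Al, aluminium at the terminal carbon) followed by iodinolysis with retention gives the E-trisubstituted alkenyl iodide that becomes C10=C11.

Step 7
Reactants: 5 (5S,6S)-5-bromo-6-ethenyl-2,6-dimethylcyclohex-1-en-1-yl trifluoromethanesulfonate; 9 (E)-1-iodo-2,6-dimethylhepta-1,5-diene
Product: 11 (5S,6S)-5-bromo-6-[(E)-4,8-dimethylnona-3,7-dien-1-yl]-2,6-dimethylcyclohex-1-en-1-yl trifluoromethanesulfonate, via alkylborane 10 (not isolated)
Conditions: 9-BBN, THF, rt; then 9, PdCl2(dppf) (5 mol %; dppf = 1,1'-bis(diphenylphosphino)ferrocene), AsPh3, Cs2CO3, DMF/H2O, rt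
Reagents that add atoms: none
Why: Anti-Markovnikov hydroboration of the monosubstituted ethenyl group (the enol triflate alkene is inert) and B-alkyl Suzuki–Miyaura coupling with retention of alkene geometry; the unhindered alkenyl iodide undergoes oxidative addition far faster than the tetrasubstituted triflate next to the quaternary carbon, which is saved for step 12.

Step 8
Reactants: 11 (5S,6S)-5-bromo-6-[(E)-4,8-dimethylnona-3,7-dien-1-yl]-2,6-dimethylcyclohex-1-en-1-yl trifluoromethanesulfonate
Product: 12 (5S,6S)-5-bromo-6-{2-[(2S,3S)-3-{2-[(2S)-3,3-dimethyloxiran-2-yl]ethyl}-3-methyloxiran-2-yl]ethyl}-2,6-dimethylcyclohex-1-en-1-yl trifluoromethanesulfonate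
Conditions: L-fructose-derived Shi ketone (1,2:4,5-di-O-isopropylidene-β-L-erythro-2,3-hexodiulo-2,6-pyranose, 0.6 equiv), KHSO5 (as 2KHSO5·KHSO4·K2SO4), K2CO3, Bu4NHSO4, MeCN/CH2(OMe)2/aq. Na2B4O7 buffer (pH 10.5), 0 °C
Reagents that add atoms: potassium peroxymonosulfate [K+].[O-]OS(=O)(=O)O
Why: Shi asymmetric epoxidation (chiral dioxirane, spiro transition state) of both electron-rich trisubstituted alkenes in one operation; this ketone antipode gives the 10S,11S and 14S epoxides under catalyst control, and the electron-poor enol triflate alkene does not react.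

Step 9
Reactants: 13 2-methylphenol
Product: 14 4-bromo-2-methylphenol
Conditions: NBS (1.0 equiv), MeCN, 0 °C
Reagents that add atoms: N-bromosuccinimide O=C1CCC(=O)N1Br
Why: Electrophilic aromatic bromination para to the hydroxyl group, which MeCN favours over the hindered ortho position.

Step 10
Reactants: 14 4-bromo-2-methylphenol
Product: 15 (4-bromo-2-methylphenoxy)(tert-butyl)dimethylsilane
Conditions: tBuMe2SiCl, imidazole, DMF, rt
Reagents that add atoms: tert-butyldimethylsilyl chloride CC(C)(C)[Si](C)(C)Cl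
Why: Silylation of the phenol, which masks the acidic OH for the radical, organozinc and acyl bromide chemistry that follows.

Step 11
Reactants: 15 (4-bromo-2-methylphenoxy)(tert-butyl)dimethylsilane
Product: 16 [4-bromo-2-(bromomethyl)phenoxy](tert-butyl)dimethylsilane
Conditions: NBS (1.05 equiv), 2,2'-azobis(2-methylpropionitrile) (5 mol %), PhCF3, 85 °C
Reagents that add atoms: N-bromosuccinimide O=C1CCC(=O)N1Br
Why: Wohl–Ziegler radical bromination at the only benzylic position.

Step 12
Reactants: 12 bis-epoxy enol triflate (product of step 8); 16 [4-bromo-2-(bromomethyl)phenoxy](tert-butyl)dimethylsilane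
Product: 18 tert-butyl{4-bromo-2-[((5S,6S)-5-bromo-6-{2-[(2S,3S)-3-{2-[(2S)-3,3-dimethyloxiran-2-yl]ethyl}-3-methyloxiran-2-yl]ethyl}-2,6-dimethylcyclohex-1-en-1-yl)methyl]phenoxy}dimethylsilane, via benzylzinc bromide 17 (not isolated)
Conditions: 16, Zn, LiCl, THF, 0 °C → rt; then 12, PdCl2(dppf) (5 mol %), THF, 50 °C, slow addition of the zinc reagent
Reagents that add atoms: none
Why: LiCl-assisted zinc insertion into the benzylic C–Br bond and Negishi sp2–sp3 coupling; the bidentate-phosphine palladium catalyst engages the alkenyl triflate in preference to the electron-rich aryl bromide, the benzyl group cannot β-eliminate, and the weakly Lewis acidic zinc reagent in THF leaves the epoxides and all stereocentres intact.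

Step 13
Reactants: 18 aryl bromide bis-epoxide (product of step 12)
Product: 20 tert-butyldimethylsilyl ether of the (6S,7S,10S,11S,14S)-6,15-dibromo-10,11-epoxy macrolide (bromophycolide A skeleton with the C10/C11 bromohydrin still an epoxide), via aroyl bromide 19 (not isolated)
Conditions: Pd(P(tBu)3)2 (10 mol %), CO (5 atm), toluene (0.002 M, 18 added over 12 h), 90 °C
Reagents that add atoms: carbon monoxide [C-]#[O+]
Why: Proposed new method: palladium-catalysed carbonylative bromo-acylation of an epoxide with halide relay — oxidative addition of the aryl bromide to monoligated zerovalent palladium, CO insertion and P(tBu)3/CO-induced C(acyl)–Br reductive elimination release aroyl bromide 19 reversibly; the 14,15-epoxide oxygen captures it (O-acylated oxiranium bromide ion pair) and bromide collapses on the tertiary, more cation-stabilising C15, so the C14–O bond is never broken (14S retained), the bromine of 18 becomes the C15–Br and the 15-membered lactone closes in preference to the strained 11- or 12-membered rings available from the 10,11-epoxide; the closest known chemistry is the palladium/P(tBu)3-catalysed carbonylation of aryl halides to aroyl halides combined with the uncatalysed addition of acyl bromides to epoxides giving β-bromoalkyl esters.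

Step 14
Reactants: 20 silyl-protected epoxy macrolide (product of step 13)
Product: 21 bromophycolide A tert-butyldimethylsilyl ether
Conditions: Li2NiBr4, THF, 0 °C → rt; aq. work-up
Reagents that add atoms: dilithium tetrabromonickelate [Li+].[Li+].[Ni+2].[Br-].[Br-].[Br-].[Br-]
Why: SN2 opening of the trisubstituted epoxide by soft, weakly Lewis acidic bromide at the less substituted carbon C10 with inversion (10S → 10R) while the C11–O bond and 11S are retained, giving the anti bromohydrin; the tertiary bromide, ester and silyl ether are inert.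

Step 15
Reactants: 21 bromophycolide A tert-butyldimethylsilyl ether
Product: 22 bromophycolide A
Conditions: HF·pyridine, THF/pyridine, 0 °C → rt
Reagents that add atoms: none
Why: Fluoride-mediated cleavage of the aryl silyl ether under mildly acidic conditions that spare the bromohydrin (no base, so no epoxide re-closure), the tertiary bromide and the lactone.

Compound list
1 | 2-methylcyclohex-2-en-1-one | CC1=CCCCC1=O | starting material
2 | (S)-1-ethenyl-2-methylcyclohex-2-en-1-ol | O[C@]1(C=C)CCCC=C1C | intermediate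
3 | (2S,3S)-3-bromo-2-ethenyl-2-methylcyclohexan-1-one | O=C1CCC[C@H](Br)[C@@]1(C)C=C | intermediate
4 | (2S,3S,6RS)-3-bromo-2-ethenyl-2,6-dimethylcyclohexan-1-one (C6 epimer mixture) | O=C1C(C)CC[C@H](Br)[C@@]1(C)C=C | intermediate
5 | (5S,6S)-5-bromo-6-ethenyl-2,6-dimethylcyclohex-1-en-1-yl trifluoromethanesulfonate | CC1=C(OS(=O)(=O)C(F)(F)F)[C@](C)(C=C)[C@@H](Br)CC1 | intermediate
6 | 5-bromo-2-methylpent-2-ene | CC(C)=CCCBr | starting material
7 | 6-methylhept-5-en-1-yne | C#CCCC=C(C)C | intermediate
8 | [(E)-2,6-dimethylhepta-1,5-dien-1-yl]dimethylalane | C[Al](C)/C=C(\C)CCC=C(C)C | intermediate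
9 | (E)-1-iodo-2,6-dimethylhepta-1,5-diene | I/C=C(\C)CCC=C(C)C | intermediate
10 | (5S,6S)-6-[2-(9-borabicyclo[3.3.1]nonan-9-yl)ethyl]-5-bromo-2,6-dimethylcyclohex-1-en-1-yl trifluoromethanesulfonate | CC1=C(OS(=O)(=O)C(F)(F)F)[C@](C)(CCB2C3CCCC2CCC3)[C@@H](Br)CC1 | intermediate
11 | (5S,6S)-5-bromo-6-[(E)-4,8-dimethylnona-3,7-dien-1-yl]-2,6-dimethylcyclohex-1-en-1-yl trifluoromethanesulfonate | CC1=C(OS(=O)(=O)C(F)(F)F)[C@](C)(CC/C=C(\C)CCC=C(C)C)[C@@H](Br)CC1 | intermediate
12 | (5S,6S)-5-bromo-6-{2-[(2S,3S)-3-{2-[(2S)-3,3-dimethyloxiran-2-yl]ethyl}-3-methyloxiran-2-yl]ethyl}-2,6-dimethylcyclohex-1-en-1-yl trifluoromethanesulfonate | CC1=C(OS(=O)(=O)C(F)(F)F)[C@](C)(CC[C@@H]2O[C@@]2(C)CC[C@@H]2OC2(C)C)[C@@H](Br)CC1 | intermediate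
13 | 2-methylphenol | Cc1ccccc1O | starting material
14 | 4-bromo-2-methylphenol | Cc1cc(Br)ccc1O | intermediate
15 | (4-bromo-2-methylphenoxy)(tert-butyl)dimethylsilane | Cc1cc(Br)ccc1O[Si](C)(C)C(C)(C)C | intermediate
16 | [4-bromo-2-(bromomethyl)phenoxy](tert-butyl)dimethylsilane | BrCc1cc(Br)ccc1O[Si](C)(C)C(C)(C)C | intermediate
17 | {5-bromo-2-[(tert-butyldimethylsilyl)oxy]benzyl}zinc bromide | Br[Zn]Cc1cc(Br)ccc1O[Si](C)(C)C(C)(C)C | intermediate
18 | tert-butyl{4-bromo-2-[((5S,6S)-5-bromo-6-{2-[(2S,3S)-3-{2-[(2S)-3,3-dimethyloxiran-2-yl]ethyl}-3-methyloxiran-2-yl]ethyl}-2,6-dimethylcyclohex-1-en-1-yl)methyl]phenoxy}dimethylsilane | CC1=C(Cc2cc(Br)ccc2O[Si](C)(C)C(C)(C)C)[C@](C)(CC[C@@H]2O[C@@]2(C)CC[C@@H]2OC2(C)C)[C@@H](Br)CC1 | intermediate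
19 | 4-[(tert-butyldimethylsilyl)oxy]-3-{[(5S,6S)-5-bromo-6-{2-[(2S,3S)-3-{2-[(2S)-3,3-dimethyloxiran-2-yl]ethyl}-3-methyloxiran-2-yl]ethyl}-2,6-dimethylcyclohex-1-en-1-yl]methyl}benzoyl bromide | CC1=C(Cc2cc(C(Br)=O)ccc2O[Si](C)(C)C(C)(C)C)[C@](C)(CC[C@@H]2O[C@@]2(C)CC[C@@H]2OC2(C)C)[C@@H](Br)CC1 | intermediate
20 | tert-butyldimethylsilyl ether of the (6S,7S,10S,11S,14S)-6,15-dibromo-10,11-epoxy 15-membered macrolide | CC1=C2Cc3cc(ccc3O[Si](C)(C)C(C)(C)C)C(=O)O[C@H](C(C)(C)Br)CC[C@]4(C)O[C@H]4CC[C@]2(C)[C@@H](Br)CC1 | intermediate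
21 | bromophycolide A tert-butyldimethylsilyl ether (6S,7S,10R,11S,14S) | CC1=C2Cc3cc(ccc3O[Si](C)(C)C(C)(C)C)C(=O)O[C@H](C(C)(C)Br)CC[C@](C)(O)[C@H](Br)CC[C@]2(C)[C@@H](Br)CC1 | intermediate
22 | bromophycolide A (6S,7S,10R,11S,14S) | CC1=C2Cc3cc(ccc3O)C(=O)O[C@H](C(C)(C)Br)CC[C@](C)(O)[C@H](Br)CC[C@]2(C)[C@@H](Br)CC1 | target

Total step count: 15. Longest linear sequence: 10 steps (steps 1, 2, 3, 4, 7, 8, 12, 13, 14, 15).

Steps most likely to fail

Step 13 (the proposed new step). The release of the aroyl bromide from palladium or its capture by the epoxide may be too slow. The fallback uses only known reactions and makes the acyl bromide stoichiometrically instead of catalytically. It sets out from 18: ordinary palladium-catalysed hydroxycarbonylation (Pd(OAc)2, Xantphos, CO 1 atm, H2O, Et3N, 1,4-dioxane, 70 °C) gives the seco benzoic acid F1. The acid is converted under neutral conditions with 1-bromo-N,N,2-trimethylprop-1-en-1-amine (CH2Cl2, 0.002 M, 0 °C → rt) into aroyl bromide 19, where the route is rejoined. Compound 19 then closes to 20 by the known addition of an acyl bromide across an epoxide to give a β-bromoalkyl ester.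

Step 12. The zinc salts may damage the epoxides, or the hindered triflate may lose out to the aryl bromide. The fallback changes the order of fragment union so that no epoxide meets the zinc reagent and the coupling can be forced. It sets out from 5: Negishi coupling of 5 with 17 (PdCl2(dppf), THF, 65 °C) gives the ethenyl-substituted aryl bromide F2. 9-BBN hydroboration of its ethenyl group gives the alkylborane F3, which is coupled without isolation with 9 (PdCl2(dppf), K3PO4, DMF, 50 °C; the alkenyl iodide reacts before the electron-rich aryl bromide) to the triene F4. Double Shi epoxidation as in step 8, now relying on the steric shielding of the tetrasubstituted ring alkene, comes back to the route at 18.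

Step 1. Unsubstituted divinylzinc may give low enantioselectivity with this catalyst. The fallback replaces asymmetric catalysis by resolution and sets out from 1: CH2=CHMgBr with CeCl3 (THF, −78 °C) gives the racemic alcohol, that is 2 together with its enantiomer (R)-1-ethenyl-2-methylcyclohex-2-en-1-ol F5. The stereospecific rearrangement of step 2 on this mixture gives 3 together with its mirror image (2R,3R)-3-bromo-2-ethenyl-2-methylcyclohexan-1-one F6, which is removed by preparative chiral supercritical-fluid chromatography. The route is rejoined at 3.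

Further compounds
F1 | step 13 | 4-[(tert-butyldimethylsilyl)oxy]-3-{[(5S,6S)-5-bromo-6-{2-[(2S,3S)-3-{2-[(2S)-3,3-dimethyloxiran-2-yl]ethyl}-3-methyloxiran-2-yl]ethyl}-2,6-dimethylcyclohex-1-en-1-yl]methyl}benzoic acid | CC1=C(Cc2cc(C(O)=O)ccc2O[Si](C)(C)C(C)(C)C)[C@](C)(CC[C@@H]2O[C@@]2(C)CC[C@@H]2OC2(C)C)[C@@H](Br)CC1
F2 | step 12 | tert-butyl(4-bromo-2-{[(5S,6S)-5-bromo-6-ethenyl-2,6-dimethylcyclohex-1-en-1-yl]methyl}phenoxy)dimethylsilane | CC1=C(Cc2cc(Br)ccc2O[Si](C)(C)C(C)(C)C)[C@](C)(C=C)[C@@H](Br)CC1
F3 | step 12 | {2-[((5S,6S)-6-[2-(9-borabicyclo[3.3.1]nonan-9-yl)ethyl]-5-bromo-2,6-dimethylcyclohex-1-en-1-yl)methyl]-4-bromophenoxy}(tert-butyl)dimethylsilane | CC1=C(Cc2cc(Br)ccc2O[Si](C)(C)C(C)(C)C)[C@](C)(CCB2C3CCCC2CCC3)[C@@H](Br)CC1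
F4 | step 12 | tert-butyl{4-bromo-2-[((5S,6S)-5-bromo-6-[(E)-4,8-dimethylnona-3,7-dien-1-yl]-2,6-dimethylcyclohex-1-en-1-yl)methyl]phenoxy}dimethylsilane | CC1=C(Cc2cc(Br)ccc2O[Si](C)(C)C(C)(C)C)[C@](C)(CC/C=C(\C)CCC=C(C)C)[C@@H](Br)CC1
F5 | step 1 | (R)-1-ethenyl-2-methylcyclohex-2-en-1-ol | O[C@@]1(C=C)CCCC=C1C
F6 | step 1 | (2R,3R)-3-bromo-2-ethenyl-2-methylcyclohexan-1-one | O=C1CCC[C@@H](Br)[C@]1(C)C=C
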